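**Retrosynthetic overview**
- The target is cut at the exocyclic C=C of ring A: an aldol condensation joins the (S)-isobutenyl γ-lactone to a C17 butenolide aldehyde. The only stereocentre arrives with the lactone.
- The butenolide aldehyde comes from a homofarnesyl butenolide by terminal bromohydrin/epoxide/periodate cleavage of the isopropylidene end.
- The homofarnesyl butenolide comes from farnesylacetic acid (as its N-acyloxyphthalimide) and 4-bromofuran-2(5H)-one by a photochemical nickel-catalysed decarboxylative alkenylation, the key C(sp3)–C(sp2) bond.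
- Farnesylacetic acid comes from (2E,6E)-farnesyl bromide and the acetic acid dianion; the lactone comes from the L-glutamic-acid-derived (S)-5-(hydroxymethyl)butanolide by oxidation and Wittig olefination.
- Ring order: no ring is built. Ring B (butenolide) is attached first; ring A (chiral γ-lactone) is bought and coupled last.

Assumption: (2E,6E)-farnesyl bromide, 4-bromofuran-2(5H)-one and (S)-5-(hydroxymethyl)dihydrofuran-2(3H)-one are bought; the target is the (5S), all-E isomer read from the SMILES.

**Step 1**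
Reactants: 1 (2E,6E)-1-bromo-3,7,11-trimethyldodeca-2,6,10-triene (farnesyl bromide); 2 acetic acid
Product: 3 farnesylacetic acid (4E,8E)-5,9,13-trimethyltetradeca-4,8,12-trienoic acid
Conditions: 2 (1.3 equiv), LiN(iPr)2 (2.7 equiv), THF/DMPU, 0 → 35 °C; then 1, 0 °C → rt; 1 M HCl work-up
Reagents that add atoms: none
Why: SN2 alkylation of the acetic acid dianion (carboxylic acid dianion alkylation) at the primary allylic bromide adds the two-carbon acid handle and leaves both E-alkenes untouched.

**Step 2**
Reactants: 3 farnesylacetic acid; 4 4-bromofuran-2(5H)-one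
Product: 6 butenolide 4-[(3E,7E)-4,8,12-trimethyltrideca-3,7,11-trien-1-yl]furan-2(5H)-one, via N-acyloxyphthalimide 5 (not isolated)
Conditions: N-hydroxyphthalimide (1.05 equiv), N,N'-diisopropylcarbodiimide (1.05 equiv), DMA, rt, 2 h; then 4 (1.5 equiv), NiBr2·glyme (10 mol%), 4,4'-di-tert-butyl-2,2'-bipyridine (12 mol%), 2,4,5,6-tetrakis(carbazol-9-yl)isophthalonitrile (4CzIPN, 2 mol%), Hantzsch ester (1.5 equiv), NaHCO3 (2 equiv), degassed, 450 nm LEDs, 25 °C
Reagents that add atoms: none
Why: Proposed new method: a photochemical nickel-catalysed reductive decarboxylative alkenylation with a vinylogous acyl bromide as the C(sp2) partner — blue-light-excited 4CzIPN is reduced by the Hantzsch ester, the reduced dye fragments 5 to the primary homoallylic radical, CO2 and phthalimide and keeps nickel zerovalent, zerovalent nickel inserts into the activated C4–Br bond of 4, the divalent alkenylnickel bromide captures the radical and the trivalent nickel species reductively eliminates the bond that attaches ring B, with fast capture by nickel and Hantzsch ester scavenging of any bromine atoms expected to protect the E-alkenes from the slow reversible 3-exo closure of the radical; the closest known reaction type is the nickel-catalysed photo- or electroreductive decarboxylative arylation/alkenylation of N-acyloxyphthalimides with aryl and simple alkenyl halides, to my knowledge not yet shown for a 4-halofuran-2(5H)-one.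

**Step 3**
Reactants: 6 butenolide from step 2
Product: 8 epoxide 4-[(3E,7E)-10-(3,3-dimethyloxiran-2-yl)-4,8-dimethyldeca-3,7-dien-1-yl]furan-2(5H)-one, via bromohydrin 7 (not isolated)
Conditions: NBS (1.1 equiv), THF/H2O 3:1, 0 °C; then K2CO3, MeOH, 0 °C, 30 min
Reagents that add atoms: water, O
Why: van Tamelen terminal-selective bromohydrin formation (Markovnikov opening of the bromonium ion by water on the exposed end of the coiled polyene) followed by Williamson closure to the epoxide; the electron-poor butenolide alkene is inert to NBS and the new racemic centre is erased in step 4.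

**Step 4**
Reactants: 8 terminal epoxide
Product: 9 aldehyde (4E,8E)-4,8-dimethyl-11-(5-oxo-2,5-dihydrofuran-3-yl)undeca-4,8-dienal
Conditions: H5IO6 (1.2 equiv), THF/Et2O, 0 °C → rt
Reagents that add atoms: none
Why: Periodic acid opens the epoxide to the glycol and cleaves it (Malaprade glycol cleavage) to the aldehyde and acetone, a standard end-group degradation of terminal terpenoid epoxides that spares trisubstituted alkenes and the butenolide.

**Step 5**
Reactants: 10 (S)-5-(hydroxymethyl)dihydrofuran-2(3H)-one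
Product: 11 (S)-5-oxotetrahydrofuran-2-carbaldehyde
Conditions: Dess–Martin periodinane (1.2 equiv), CH2Cl2, 0 °C → rt; filtered and used crude
Reagents that add atoms: none
Why: Dess–Martin oxidation of the primary alcohol under neutral, non-epimerising conditions; the (S) centre bought with 10 is not touched.

**Step 6**
Reactants: 11 (S)-5-oxotetrahydrofuran-2-carbaldehyde; 12 isopropyltriphenylphosphonium iodide
Product: 13 (5S)-5-(2-methylprop-1-en-1-yl)dihydrofuran-2(3H)-one
Conditions: 12 (1.3 equiv), n-BuLi (1.25 equiv), THF, 0 °C; then 11, −78 → 0 °C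
Reagents that add atoms: none
Why: Wittig olefination with the non-stabilised isopropylidene ylide at low temperature; the stereocentre is not a reacting centre and a slight deficit of base avoids its enolisation, so (S) is kept.

**Step 7**
Reactants: 13 (5S)-5-(2-methylprop-1-en-1-yl)dihydrofuran-2(3H)-one; 9 butenolide aldehyde
Product: 16 target (3E,5S)-3-[(4E,8E)-4,8-dimethyl-11-(5-oxo-2,5-dihydrofuran-3-yl)undeca-4,8-dien-1-ylidene]-5-(2-methylprop-1-en-1-yl)dihydrofuran-2(3H)-one, via lithium aldolate 14 (not isolated), via mesylate 15 (not isolated)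
Conditions: LiN(SiMe3)2 (1.05 equiv), THF, −78 °C; 9 (1.0 equiv), −78 °C, 30 min; MsCl (1.5 equiv), −78 → 0 °C; DBU (3 equiv), 0 °C → rt
Reagents that add atoms: none
Why: Aldol addition of the lithium enolate of 13 to the aldehyde of 9, mesylation of the aldolate and DBU-induced E1cB elimination (aldol condensation) give the thermodynamically preferred (E)-alkylidene lactone; C5 stays (S) because it is not enolisable.

**Compound list**
1 | (2E,6E)-1-bromo-3,7,11-trimethyldodeca-2,6,10-triene (farnesyl bromide) | CC(C)=CCC/C(C)=C/CC/C(C)=C/CBr | starting material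
2 | acetic acid | CC(=O)O | starting material
3 | (4E,8E)-5,9,13-trimethyltetradeca-4,8,12-trienoic acid (farnesylacetic acid) | CC(C)=CCC/C(C)=C/CC/C(C)=C/CCC(=O)O | intermediate
4 | 4-bromofuran-2(5H)-one | O=C1C=C(Br)CO1 | starting material
5 | 1,3-dioxoisoindolin-2-yl (4E,8E)-5,9,13-trimethyltetradeca-4,8,12-trienoate | CC(C)=CCC/C(C)=C/CC/C(C)=C/CCC(=O)ON1C(=O)c2ccccc2C1=O | intermediate (not isolated)
6 | 4-[(3E,7E)-4,8,12-trimethyltrideca-3,7,11-trien-1-yl]furan-2(5H)-one | CC(C)=CCC/C(C)=C/CC/C(C)=C/CCC1=CC(=O)OC1 | intermediate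
7 | 4-[(3E,7E)-11-bromo-12-hydroxy-4,8,12-trimethyltrideca-3,7-dien-1-yl]furan-2(5H)-one (racemic at C11') | CC(C)(O)C(Br)CC/C(C)=C/CC/C(C)=C/CCC1=CC(=O)OC1 | intermediate (not isolated)
8 | 4-[(3E,7E)-10-(3,3-dimethyloxiran-2-yl)-4,8-dimethyldeca-3,7-dien-1-yl]furan-2(5H)-one (racemic at the oxirane carbon) | CC1(C)OC1CC/C(C)=C/CC/C(C)=C/CCC2=CC(=O)OC2 | intermediate
9 | (4E,8E)-4,8-dimethyl-11-(5-oxo-2,5-dihydrofuran-3-yl)undeca-4,8-dienal | O=CCC/C(C)=C/CC/C(C)=C/CCC1=CC(=O)OC1 | intermediate
10 | (S)-5-(hydroxymethyl)dihydrofuran-2(3H)-one | OC[C@@H]1CCC(=O)O1 | starting material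
11 | (S)-5-oxotetrahydrofuran-2-carbaldehyde | O=C[C@@H]1CCC(=O)O1 | intermediate
12 | isopropyltriphenylphosphonium iodide | CC(C)[P+](c1ccccc1)(c1ccccc1)c1ccccc1.[I-] | starting material
13 | (5S)-5-(2-methylprop-1-en-1-yl)dihydrofuran-2(3H)-one | CC(C)=C[C@@H]1CCC(=O)O1 | intermediate
14 | lithium (4E,8E)-4,8-dimethyl-1-[(5S)-5-(2-methylprop-1-en-1-yl)-2-oxotetrahydrofuran-3-yl]-11-(5-oxo-2,5-dihydrofuran-3-yl)undeca-4,8-dien-1-olate (diastereomer mixture at C3 and C1') | CC(C)=C[C@@H]1CC(C([O-])CC/C(C)=C/CC/C(C)=C/CCC2=CC(=O)OC2)C(=O)O1.[Li+] | intermediate (not isolated)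
15 | (4E,8E)-4,8-dimethyl-1-[(5S)-5-(2-methylprop-1-en-1-yl)-2-oxotetrahydrofuran-3-yl]-11-(5-oxo-2,5-dihydrofuran-3-yl)undeca-4,8-dien-1-yl methanesulfonate (diastereomer mixture) | CC(C)=C[C@@H]1CC(C(OS(C)(=O)=O)CC/C(C)=C/CC/C(C)=C/CCC2=CC(=O)OC2)C(=O)O1 | intermediate (not isolated)
16 | (3E,5S)-3-[(4E,8E)-4,8-dimethyl-11-(5-oxo-2,5-dihydrofuran-3-yl)undeca-4,8-dien-1-ylidene]-5-(2-methylprop-1-en-1-yl)dihydrofuran-2(3H)-one | CC(C)=C[C@@H]1C/C(=C\CC/C(C)=C/CC/C(C)=C/CCC2=CC(=O)OC2)C(=O)O1 | target

**Totals**
Total step count: 7. Longest linear sequence: 5 steps (1 → 3 → 6 → 8 → 9 → 16); the lactone branch (10 → 11 → 13) is 2 steps.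

**Steps most likely to fail**

Step 2 (the new step). The risks are hydrodebromination or homocoupling of 4, nucleophilic attack on the vinylogous acyl bromide, and partial E/Z erosion at the nearest alkene through the homoallylic radical. The fallback uses known chemistry; it sets out from 1 and comes back at 6. Alkylation of 1 with the dianion of ethyl acetoacetate (NaH, then n-BuLi, THF, 0 °C; Weiler alkylation) gives the β-keto ester ethyl (6E,10E)-7,11,15-trimethyl-3-oxohexadeca-6,10,14-trienoate F1. Tf2O with aqueous LiOH in hexanes gives the (Z)-enol triflate ethyl (2Z,6E,10E)-7,11,15-trimethyl-3-(trifluoromethylsulfonyloxy)hexadeca-2,6,10,14-tetraenoate F2. Stille coupling with Bu3SnCH2OH (Pd(PPh3)4, dioxane, 80 °C) gives the hydroxymethyl enoate ethyl (2Z,6E,10E)-3-(hydroxymethyl)-7,11,15-trimethylhexadeca-2,6,10,14-tetraenoate F3, which lactonises on the spot to 6.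

Step 6. Aldehyde 11 is hydrate-prone and its α-acyloxy centre is labile toward the basic, hindered isopropylidene ylide, so low yield or partial racemisation is possible. The fallback sets out from 11 and comes back at 13. The small, fast methylene ylide Ph3P=CH2 (from Ph3PCH3Br and KN(SiMe3)2, THF, −78 °C) gives the vinyl lactone (5S)-5-ethenyldihydrofuran-2(3H)-one F4. Cross-metathesis of F4 with excess 2-methyl-2-butene (second-generation Grubbs catalyst (H2IMes)(PCy3)Cl2Ru=CHPh, CH2Cl2, 40 °C) then builds the trisubstituted alkene of 13 under neutral conditions.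

Step 7. The risks are proton transfer from the C5 methylene of ring B to the enolate or to DBU, retro-aldol during mesylation, and an E/Z mixture. The fallback sets out from 13 and comes back at 16. LiN(iPr)2 and ClP(O)(OEt)2 (THF, −78 °C) give the enol phosphate diethyl (5S)-5-(2-methylprop-1-en-1-yl)-4,5-dihydrofuran-2-yl phosphate F5. A second portion of LiN(iPr)2 rearranges it (1,3 O→C phosphoryl shift) to the α-phosphono lactone diethyl [(5S)-5-(2-methylprop-1-en-1-yl)-2-oxotetrahydrofuran-3-yl]phosphonate F6. Horner–Wadsworth–Emmons olefination of 9 with F6 (LiCl, DBU, MeCN, 0 °C) gives 16, E major, with the Z isomer removed by chromatography.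

**Further compounds**
F1 | step 2 | ethyl (6E,10E)-7,11,15-trimethyl-3-oxohexadeca-6,10,14-trienoate | CC(C)=CCC/C(C)=C/CC/C(C)=C/CCC(=O)CC(=O)OCC
F2 | step 2 | ethyl (2Z,6E,10E)-7,11,15-trimethyl-3-(trifluoromethylsulfonyloxy)hexadeca-2,6,10,14-tetraenoate | CC(C)=CCC/C(C)=C/CC/C(C)=C/CC/C(OS(=O)(=O)C(F)(F)F)=C/C(=O)OCC
F3 | step 2 | ethyl (2Z,6E,10E)-3-(hydroxymethyl)-7,11,15-trimethylhexadeca-2,6,10,14-tetraenoate | CC(C)=CCC/C(C)=C/CC/C(C)=C/CC/C(CO)=C/C(=O)OCC
F4 | step 6 | (5S)-5-ethenyldihydrofuran-2(3H)-one | C=C[C@@H]1CCC(=O)O1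
F5 | step 7 | diethyl (5S)-5-(2-methylprop-1-en-1-yl)-4,5-dihydrofuran-2-yl phosphate | CCOP(=O)(OCC)OC1=CC[C@@H](C=C(C)C)O1
F6 | step 7 | diethyl [(5S)-5-(2-methylprop-1-en-1-yl)-2-oxotetrahydrofuran-3-yl]phosphonate (mixture at C3) | CCOP(=O)(OCC)C1C[C@@H](C=C(C)C)OC1=O
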